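**Retrosynthetic overview**

1. Ring A is the six-membered 1,3,5-tricarbonyl ring, numbered as the drawn dienone: C1 ketone, C2 acyl-bearing, C3 enol, C4 cyclopentylmethyl-bearing, C5 enol, C6 quaternary. The last disconnection removes the C2 acyl group, giving (R)-2-methylbutanoic acid and the acyl-free trione.
2. Ring A is then cut at C4–C5 (ring-closing Dieckmann bond) and C2–C3 (Claisen acylation). Both bonds are made in one pot from a keto ester (C1, C2, C5, C6) and a lactone (C3, C4 and the cyclopentane).
3. Enabling feature: C5 is a carboxyl-level carbon attached to C6, a quaternary carbon without hydrogen, and C4 is the γ-carbon of the C1/C3 β-diketone. In the open-chain 3,5-dioxo ester only C4 can take the second negative charge, and it lies six atoms from the ester carbon.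
4. The tertiary cyclopentanol oxygen is tied to the future C3 as a δ-lactone. This temporary ring protects the alcohol, activates C3 as acyl donor and is opened in the key step. The cyclopentane comes from (S)-limonene (ring cleavage, intramolecular aldol); the quaternary centre comes from auxiliary-controlled prenylation of methyl 2-methylacetoacetate.
5. Order of ring formation: cyclopentane (step 2), temporary lactone (step 4), ring A (step 7, with loss of the lactone ring).

Key step: step 7

Assumption: the toluene/HMPA protocol with the L-valine auxiliary is taken to give the (2S)-keto ester; the sense of induction in this aza-enolate alkylation depends on the ligand on lithium, so the configuration would be checked at that stage and D-valine tert-butyl ester used if it is opposite.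
Assumption: (R)-2-methylbutanoic acid is taken as commercially available, and L-valine tert-butyl ester is used as the free base liberated from its commercial hydrochloride; the target is treated as the drawn enol tautomer of the 2-acylcyclohexane-1,3,5-trione.

**Route**

Step 1
Reactants: 1 (S)-(−)-limonene
Product: 3 (3S)-6-oxo-3-(prop-1-en-2-yl)heptanal, via secondary ozonide 2 (not isolated)
Conditions: O3 (1.0 equiv), CH2Cl2, −78 °C; then Me2S, −78 °C to rt
Reagents that add atoms: ozone, [O-][O+]=O
Why: Chemoselective ozonolysis with reductive work-up; one equivalent of ozone at −78 °C should react faster with the electron-rich trisubstituted ring alkene than with the 1,1-disubstituted isopropenyl group, and the stereocentre is not touched.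

Step 2
Reactants: 3 (3S)-6-oxo-3-(prop-1-en-2-yl)heptanal
Product: 4 (1R,2S,5S)-2-hydroxy-2-methyl-5-(prop-1-en-2-yl)cyclopentane-1-carbaldehyde
Conditions: piperidine (0.2 equiv), AcOH (0.2 equiv), Et2O, 0 °C to rt, stopped at the aldol stage; used crude
Reagents that add atoms: none
Why: Amine-catalysed intramolecular aldol addition (5-enolexo, aldehyde enamine onto the methyl ketone); the limonene-derived centre controls both new ones, because the epimerisable formyl-bearing carbon should settle trans to the neighbouring isopropenyl group and the reversible aldol should place the carbinol methyl anti and the hydroxyl cis (hydrogen-bonded) to the formyl group, while low temperature holds back dehydration.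

Step 3
Reactants: 4 (1R,2S,5S)-2-hydroxy-2-methyl-5-(prop-1-en-2-yl)cyclopentane-1-carbaldehyde; 5 methyl (triphenylphosphoranylidene)acetate
Product: 6 methyl (2E)-3-[(1R,2S,5S)-2-hydroxy-2-methyl-5-(prop-1-en-2-yl)cyclopentyl]prop-2-enoate
Conditions: 5 (1.2 equiv), CH2Cl2, rt
Reagents that add atoms: methyl (triphenylphosphoranylidene)acetate (5), COC(=O)C=P(c1ccccc1)(c1ccccc1)c1ccccc1
Why: Wittig olefination with a stabilised ylide should give the E-enoate under neutral conditions that spare the retro-aldol-prone and dehydration-prone β-hydroxy aldehyde.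

Step 4
Reactants: 6 methyl (2E)-3-[(1R,2S,5S)-2-hydroxy-2-methyl-5-(prop-1-en-2-yl)cyclopentyl]prop-2-enoate
Product: 8 (4aR,5S,7aS)-7a-methyl-5-(prop-1-en-2-yl)hexahydrocyclopenta[b]pyran-2(3H)-one, via hydroxy ester 7 (not isolated)
Conditions: Mg turnings, MeOH, 0 °C to rt; aq. NH4Cl; then PPTS (cat.), toluene, 80 °C
Reagents that add atoms: none
Why: Dissolving-metal conjugate reduction (Mg in MeOH) should saturate only the ester-conjugated alkene, and the cis relation of the tertiary hydroxyl and the propanoate arm then allows acid-catalysed lactonisation to the cis-fused δ-lactone, which masks the alcohol and activates the acyl carbon.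

Step 5
Reactants: 9 methyl 2-methyl-3-oxobutanoate; 10 L-valine tert-butyl ester
Product: 11 methyl (2Z)-3-{[(2S)-1-tert-butoxy-3-methyl-1-oxobutan-2-yl]amino}-2-methylbut-2-enoate
Conditions: BF3·OEt2 (cat.), benzene, reflux, Dean–Stark trap
Reagents that add atoms: L-valine tert-butyl ester (10), CC(C)[C@H](N)C(=O)OC(C)(C)C
Why: Acid-catalysed condensation of a β-keto ester with a primary amine under water removal should give the hydrogen-bonded Z-enamino ester.

Step 6
Reactants: 11 methyl (2Z)-3-{[(2S)-1-tert-butoxy-3-methyl-1-oxobutan-2-yl]amino}-2-methylbut-2-enoate; 12 prenyl bromide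
Product: 15 methyl (2S)-2-acetyl-2,5-dimethylhex-4-enoate, via lithio-enamine 13 (not isolated), via alkylated imine 14 (not isolated)
Conditions: LiN(iPr)2 (1.2 equiv), toluene, −78 °C; HMPA (3 equiv), then 12, −78 to −40 °C; then 1 M aq. HCl, THF, 0 °C to rt
Reagents that add atoms: prenyl bromide (12), CC(C)=CCBr; water, O
Why: Auxiliary-controlled aza-enolate alkylation; lithium in the lithio-enamine is chelated by nitrogen and the tert-butyl ester carbonyl so that the valine isopropyl group shields one face, prenyl bromide reacts in SN2 fashion at the α-carbon from the open face to set the quaternary centre, and aqueous acid hydrolyses the ketimine and returns the auxiliary.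

Step 7
Reactants: 15 methyl (2S)-2-acetyl-2,5-dimethylhex-4-enoate; 8 (4aR,5S,7aS)-7a-methyl-5-(prop-1-en-2-yl)hexahydrocyclopenta[b]pyran-2(3H)-one
Product: 18 (6R)-3,5-dihydroxy-4-{[(1R,2S,5S)-2-hydroxy-2-methyl-5-(prop-1-en-2-yl)cyclopentyl]methyl}-6-methyl-6-(3-methylbut-2-en-1-yl)cyclohexa-2,4-dien-1-one, via lithium enolate 16 (not isolated), via hydroxy diketo ester 17 (not isolated)
Conditions: 15 (1.1 equiv), LiN(iPr)2 (1.1 equiv), THF, −78 °C; 8 (1.0 equiv), −78 to 0 °C; LiN(iPr)2 (2.3 equiv), −78 °C to rt; then cold 1 M aq. HCl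
Reagents that add atoms: none
Why: Tandem Claisen condensation/Dieckmann cyclisation: the only enolisable position of 15 is the acetyl methyl group, whose lithium enolate 16 adds to the lactone carbonyl of 8, and collapse of the adduct opens the temporary lactone ring, frees the tertiary alkoxide and gives the lithium diketonate of 17 (C2–C3 bond). Two further equivalents of base deprotonate the alcohol and the diketonate, which can form its dianion only at the methylene that becomes C4 because the other flank is the quaternary carbon; this carbanion attacks the methyl ester carbon (future C5) in a 6-(enolendo)-exo-trig closure held in place by the lithium-chelated Z-diketonate, and loss of methoxide gives ring A as its stabilised enolate. The closest known reaction types are the acylation of ketone enolates by lactones and the base-induced cyclisation of 3,5-dioxo esters to cyclohexane-1,3,5-triones through their dianions, the laboratory counterpart of a polyketide Claisen cyclisation. No stereocentre is formed; the quaternary centre carries no hydrogen and cannot epimerise (its descriptor changes from S to R only through the priority rules), and the cyclopentane centres lie outside the enolate systems. The step needs attack on the lactone in preference to the neopentyl-type ester of a second molecule of 15 (secured by steric hindrance at that ester) and C- over O-cyclisation (secured by the dianion, whose terminal carbon is its most nucleophilic site, and by the drain into the triketone enolate).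

Step 8
Reactants: 18 (6R)-3,5-dihydroxy-4-{[(1R,2S,5S)-2-hydroxy-2-methyl-5-(prop-1-en-2-yl)cyclopentyl]methyl}-6-methyl-6-(3-methylbut-2-en-1-yl)cyclohexa-2,4-dien-1-one; 19 (R)-2-methylbutanoic acid
Product: 21 (6R)-3,5-dihydroxy-4-{[(1R,2S,5S)-2-hydroxy-2-methyl-5-(prop-1-en-2-yl)cyclopentyl]methyl}-6-methyl-2-[(2R)-2-methylbutanoyl]-6-(3-methylbut-2-en-1-yl)cyclohexa-2,4-dien-1-one, via enol ester 20 (not isolated)
Conditions: 19 (1.1 equiv), DCC (1.2 equiv), DMAP (0.3 equiv), CH2Cl2, 0 °C to rt
Reagents that add atoms: (R)-2-methylbutanoic acid (19), CC[C@@H](C)C(=O)O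
Why: Carbodiimide/DMAP C-acylation of a cyclic 1,3-dione (Steglich-type O-acylation followed by DMAP-relayed O-to-C acyl shift); the acyl group should end at C2, the only unsubstituted carbon between two carbonyls, where the product is held as a chelated enol, while the hindered tertiary alcohol stays free and the α-stereocentre of the acid is carried through under these mild conditions.

**Compound list**

1 | (S)-(−)-limonene, (4S)-1-methyl-4-(prop-1-en-2-yl)cyclohex-1-ene | CC1=CC[C@H](CC1)C(C)=C | starting material
2 | secondary ozonide of the ring alkene, (4S)-1-methyl-4-(prop-1-en-2-yl)-7,8,9-trioxabicyclo[4.2.1]nonane, diastereomer mixture at the ozonide carbons | CC12CC[C@H](C(C)=C)CC(OO1)O2 | intermediate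
3 | (3S)-6-oxo-3-(prop-1-en-2-yl)heptanal | CC(=O)CC[C@H](C(C)=C)CC=O | intermediate
4 | (1R,2S,5S)-2-hydroxy-2-methyl-5-(prop-1-en-2-yl)cyclopentane-1-carbaldehyde | C=C(C)[C@H]1CC[C@](C)(O)[C@@H]1C=O | intermediate
5 | methyl (triphenylphosphoranylidene)acetate | COC(=O)C=P(c1ccccc1)(c1ccccc1)c1ccccc1 | starting material
6 | methyl (2E)-3-[(1R,2S,5S)-2-hydroxy-2-methyl-5-(prop-1-en-2-yl)cyclopentyl]prop-2-enoate | C=C(C)[C@H]1CC[C@](C)(O)[C@@H]1/C=C/C(=O)OC | intermediate
7 | methyl 3-[(1R,2S,5S)-2-hydroxy-2-methyl-5-(prop-1-en-2-yl)cyclopentyl]propanoate | C=C(C)[C@H]1CC[C@](C)(O)[C@@H]1CCC(=O)OC | intermediate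
8 | (4aR,5S,7aS)-7a-methyl-5-(prop-1-en-2-yl)hexahydrocyclopenta[b]pyran-2(3H)-one, cis-fused δ-lactone | C=C(C)[C@H]1CC[C@]2(C)OC(=O)CC[C@H]12 | intermediate
9 | methyl 2-methyl-3-oxobutanoate (methyl 2-methylacetoacetate, racemic) | COC(=O)C(C)C(C)=O | starting material
10 | L-valine tert-butyl ester, tert-butyl (2S)-2-amino-3-methylbutanoate | CC(C)[C@H](N)C(=O)OC(C)(C)C | starting material
11 | methyl (2Z)-3-{[(2S)-1-tert-butoxy-3-methyl-1-oxobutan-2-yl]amino}-2-methylbut-2-enoate | COC(=O)/C(C)=C(/C)N[C@@H](C(C)C)C(=O)OC(C)(C)C | intermediate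
12 | prenyl bromide, 1-bromo-3-methylbut-2-ene | CC(C)=CCBr | starting material
13 | N-lithio derivative of 11 (lithio-enamine) | COC(=O)/C(C)=C(/C)[N-][C@@H](C(C)C)C(=O)OC(C)(C)C.[Li+] | intermediate
14 | methyl (2S)-3-{[(2S)-1-tert-butoxy-3-methyl-1-oxobutan-2-yl]imino}-2-methyl-2-(3-methylbut-2-en-1-yl)butanoate | COC(=O)[C@@](C)(CC=C(C)C)C(C)=N[C@@H](C(C)C)C(=O)OC(C)(C)C | intermediate
15 | methyl (2S)-2-acetyl-2,5-dimethylhex-4-enoate | COC(=O)[C@@](C)(CC=C(C)C)C(C)=O | intermediate
16 | lithium enolate of 15, lithium (3S)-3-(methoxycarbonyl)-3,6-dimethylhepta-1,5-dien-2-olate | COC(=O)[C@@](C)(CC=C(C)C)C(=C)[O-].[Li+] | intermediate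
17 | methyl (2S)-7-[(1R,2S,5S)-2-hydroxy-2-methyl-5-(prop-1-en-2-yl)cyclopentyl]-2-methyl-2-(3-methylbut-2-en-1-yl)-3,5-dioxoheptanoate, present in the flask as its lithium salts | C=C(C)[C@H]1CC[C@](C)(O)[C@@H]1CCC(=O)CC(=O)[C@](C)(CC=C(C)C)C(=O)OC | intermediate
18 | (6R)-3,5-dihydroxy-4-{[(1R,2S,5S)-2-hydroxy-2-methyl-5-(prop-1-en-2-yl)cyclopentyl]methyl}-6-methyl-6-(3-methylbut-2-en-1-yl)cyclohexa-2,4-dien-1-one, enol tautomer of the acyl-free trione | C=C(C)[C@H]1CC[C@](C)(O)[C@@H]1CC1=C(O)[C@@](C)(CC=C(C)C)C(=O)C=C1O | intermediate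
19 | (R)-2-methylbutanoic acid | CC[C@@H](C)C(=O)O | starting material
20 | enol (2R)-2-methylbutanoate of 18, one O-acyl regioisomer shown | C=C(C)[C@H]1CC[C@](C)(O)[C@@H]1CC1=C(O)[C@@](C)(CC=C(C)C)C(=O)C=C1OC(=O)[C@H](C)CC | intermediate
21 | (6R)-3,5-dihydroxy-4-{[(1R,2S,5S)-2-hydroxy-2-methyl-5-(prop-1-en-2-yl)cyclopentyl]methyl}-6-methyl-2-[(2R)-2-methylbutanoyl]-6-(3-methylbut-2-en-1-yl)cyclohexa-2,4-dien-1-one | C=C(C)[C@H]1CC[C@](C)(O)[C@@H]1CC1=C(O)[C@@](C)(CC=C(C)C)C(=O)C(C(=O)[C@H](C)CC)=C1O | target

**Step count and risks**

Total step count: 8. Longest linear sequence: 6 steps (steps 1, 2, 3, 4, 7, 8); steps 5 and 6 build the second fragment.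

Steps most likely to fail:

1. Step 7. The ketone enolate may take a proton from the lactone α-methylene instead of adding to the carbonyl, and the crowded trianion may close slowly or through oxygen. The fallback sets out from 8 and comes back at 18, with every intermediate isolated and the alcohol protected. Ring-opening aminolysis of 8 (MeNHOMe·HCl, AlMe3, CH2Cl2) should give the hydroxy Weinreb amide F1. Silylation (Et3SiOTf, 2,6-lutidine, −78 °C) should give the triethylsilyl ether F2. Addition of the lithium enolate 16 to F2 should give, after work-up of the stable chelated adduct, the silyl-protected diketo ester F3. Dieckmann closure of its dianion (LiN(iPr)2, 2.2 equiv, THF, −78 to 0 °C) should give the silyl-protected trione F4. HF·pyridine in THF then removes the silyl group to return 18.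

2. Step 2. The aldol adduct may dehydrate to the conjugated cyclopentene aldehyde, and the two new centres may form with poor diastereocontrol. The fallback sets out from 3 and comes back at 4, setting the centres by reagent-controlled steps. Deliberate aldol condensation (piperidine, AcOH, benzene, reflux) should give the enal F5. Luche reduction (NaBH4, CeCl3·7H2O, MeOH) should give the allylic alcohol F6. Hydroxyl-directed epoxidation (VO(acac)2, t-BuOOH, CH2Cl2) on the face away from the isopropenyl group should give the epoxy alcohol F7. NaAlH2(OCH2CH2OMe)2 in THF should open the epoxide by internal hydride delivery with inversion at the carbon next to the carbinol, giving the 1,3-diol F8. Selective oxidation of the primary alcohol (TEMPO, PhI(OAc)2) returns 4.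

3. Step 6. The facial selectivity of the aza-enolate alkylation may be insufficient or opposite to that assumed. The fallback sets out from 9 and 12 and comes back at 15 by resolution instead of auxiliary control. Alkylation of 9 with 12 (K2CO3, acetone, reflux) should give the racemic keto ester F9. A ketoreductase chosen from a panel (NADPH recycled with glucose dehydrogenase and glucose, aqueous buffer) should reduce the (2R)-ketone to the hydroxy ester F10 and leave (2S)-15, which is separated by chromatography.

**Further compounds**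

F1 | step 7 | 3-[(1R,2S,5S)-2-hydroxy-2-methyl-5-(prop-1-en-2-yl)cyclopentyl]-N-methoxy-N-methylpropanamide | C=C(C)[C@H]1CC[C@](C)(O)[C@@H]1CCC(=O)N(C)OC
F2 | step 7 | N-methoxy-N-methyl-3-[(1R,2S,5S)-2-methyl-5-(prop-1-en-2-yl)-2-(triethylsilyloxy)cyclopentyl]propanamide | C=C(C)[C@H]1CC[C@](C)(O[Si](CC)(CC)CC)[C@@H]1CCC(=O)N(C)OC
F3 | step 7 | methyl (2S)-2-methyl-2-(3-methylbut-2-en-1-yl)-7-[(1R,2S,5S)-2-methyl-5-(prop-1-en-2-yl)-2-(triethylsilyloxy)cyclopentyl]-3,5-dioxoheptanoate | C=C(C)[C@H]1CC[C@](C)(O[Si](CC)(CC)CC)[C@@H]1CCC(=O)CC(=O)[C@](C)(CC=C(C)C)C(=O)OC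
F4 | step 7 | triethylsilyl ether of 18 at the tertiary cyclopentanol oxygen | C=C(C)[C@H]1CC[C@](C)(O[Si](CC)(CC)CC)[C@@H]1CC1=C(O)[C@@](C)(CC=C(C)C)C(=O)C=C1O
F5 | step 2 | (5R)-2-methyl-5-(prop-1-en-2-yl)cyclopent-1-ene-1-carbaldehyde | C=C(C)[C@H]1CCC(C)=C1C=O
F6 | step 2 | [(5R)-2-methyl-5-(prop-1-en-2-yl)cyclopent-1-en-1-yl]methanol | C=C(C)[C@H]1CCC(C)=C1CO
F7 | step 2 | [(1S,2R,5S)-5-methyl-2-(prop-1-en-2-yl)-6-oxabicyclo[3.1.0]hexan-1-yl]methanol, epoxide oxygen anti to the isopropenyl group | C=C(C)[C@H]1CC[C@](C)(O2)[C@@]12CO
F8 | step 2 | (1S,2S,3S)-2-(hydroxymethyl)-1-methyl-3-(prop-1-en-2-yl)cyclopentan-1-ol | C=C(C)[C@H]1CC[C@](C)(O)[C@@H]1CO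
F9 | step 6 | methyl 2-acetyl-2,5-dimethylhex-4-enoate, racemic | COC(=O)C(C)(CC=C(C)C)C(C)=O
F10 | step 6 | methyl (2R)-3-hydroxy-2-methyl-2-(3-methylbut-2-en-1-yl)butanoate, carbinol configuration set by the enzyme | COC(=O)[C@](C)(CC=C(C)C)C(C)O
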